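**Plan**
Isoflavan numbering is used: O1, C2, C3, C4, C4a, C5–C8, C8a; ring A is the fused benzene ring, ring B the aryl group on C3; the target is the (3S)-isoflavan.
Retrosynthesis: C4 is raised to a ketone and C2–C3 to an alkene (isoflavone 11); O1–C8a and C2–C3 are then cut together, releasing a formate C1 unit (C2 + O1) and deoxybenzoin 8; 8 is cut at C3–C4 into a ring B benzylic Grignard reagent and a ring A Weinreb amide.
Enabling feature: on ring A the free 6-OH is para to C8a (O1 and O6 are a hydroquinone pair), so two-electron oxidation of that phenol makes C8a electrophilic, while the temporary C4 carbonyl makes C3 nucleophilic; ring A needs no halogen and no protecting group.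
Forward order: the fragments are joined at C3–C4, the pyranone ring is closed in the key step, then the ring is reduced.
Stereochemistry: C3 is set by Ru-catalysed asymmetric transfer hydrogenation with dynamic kinetic resolution (the C4 carbonyl keeps C3 epimerisable); C4–OH and the benzyl group leave by hydrogenolysis.

Key step: step 6

Remark on the chemistry: RuCl[(S,S)-TsDPEN](p-cymene) is assumed to reduce the chroman-4-one from the same face as acetophenone, giving the (4S)-carbinol; if the sense were opposite, the (R,R)-catalyst would be used.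

**Step 1**
Reactants: 1 2-hydroxy-3,4-dimethoxybenzaldehyde
Product: 2 2-(benzyloxy)-3,4-dimethoxybenzaldehyde
Conditions: BnBr, K2CO3, DMF, 60 °C
Reagents that add atoms: benzyl bromide, BrCc1ccccc1
Why: Williamson O-alkylation of the phenoxide masks the 2'-oxygen, so that ring A carries the only free phenol in step 6, and the benzyl group comes off in step 8.

**Step 2**
Reactants: 2 2-(benzyloxy)-3,4-dimethoxybenzaldehyde
Product: 3 [2-(benzyloxy)-3,4-dimethoxyphenyl]methanol
Conditions: NaBH4, MeOH, 0 °C
Reagents that add atoms: none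
Why: Borohydride reduction of the aryl aldehyde should give the benzylic alcohol cleanly.

**Step 3**
Reactants: 3 [2-(benzyloxy)-3,4-dimethoxyphenyl]methanol
Product: 4 2-(benzyloxy)-1-(chloromethyl)-3,4-dimethoxybenzene
Conditions: SOCl2, CH2Cl2, 0 °C
Reagents that add atoms: thionyl chloride, O=S(Cl)Cl
Why: Chlorodehydroxylation through the chlorosulfite is easy at this electron-rich benzylic position; the chloride should be used crude.

**Step 4**
Reactants: 5 methyl 3-hydroxy-4,5-dimethoxybenzoate
Product: 6 3-hydroxy-N,4,5-trimethoxy-N-methylbenzamide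
Conditions: MeNH(OMe)·HCl, i-PrMgCl, THF, −20 °C to 0 °C
Reagents that add atoms: N,O-dimethylhydroxylamine hydrochloride, CNOC.Cl
Why: Aminolysis of the methyl ester by the magnesium amide (Weinreb amide formation) should proceed with the phenol carried as its magnesium phenoxide.

**Step 5**
Reactants: 4 2-(benzyloxy)-1-(chloromethyl)-3,4-dimethoxybenzene, 6 3-hydroxy-N,4,5-trimethoxy-N-methylbenzamide
Product: 8 2-[2-(benzyloxy)-3,4-dimethoxyphenyl]-1-(3-hydroxy-4,5-dimethoxyphenyl)ethan-1-one, via benzylic Grignard reagent 7 (not isolated)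
Conditions: 4, Mg, THF, 0 °C; then added to 6 (pre-treated with i-PrMgCl), THF, 0 °C to rt; aq NH4Cl
Reagents that add atoms: none
Why: Weinreb ketone synthesis forms the C3–C4 bond, the chelated tetrahedral adduct preventing over-addition and surviving until work-up.

**Step 6**
Reactants: 8 2-[2-(benzyloxy)-3,4-dimethoxyphenyl]-1-(3-hydroxy-4,5-dimethoxyphenyl)ethan-1-one
Product: 11 3-[2-(benzyloxy)-3,4-dimethoxyphenyl]-6-hydroxy-7,8-dimethoxy-4H-chromen-4-one, via hydroxymethylene ketone 9 (not isolated), via 8aH-dienone 10 (not isolated)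
Conditions: HCO2Et, NaH, THF, 0 °C to rt; AcOH, evaporate; then PhI(OAc)2 (one equivalent), (CF3)2CHOH, −20 °C to 0 °C
Reagents that add atoms: ethyl formate, CCOC=O
Why: Proposed new method: Claisen C-formylation of the ketone enolate of 8 with ethyl formate makes the C2–C3 bond and leaves the formate carbonyl oxygen as the enol oxygen O1 of 9; PhI(OAc)2 (trivalent iodine) then oxidises the only free phenol, the 6-OH of ring A, to an aryloxy-iodane or phenoxenium-type species, O1 adds at C8a (para to the phenol oxygen), PhI and AcOH are lost, and the 8aH-dienone 10 tautomerises to the aromatic 6-hydroxychromone 11. The closest known reaction types are the trivalent-iodine oxidative dearomatisation of phenols with capture by a tethered oxygen nucleophile and the oxidative phenolic C–O coupling that converts hydroxybenzophenones into xanthones, while the formylation is the standard first half of deoxybenzoin-to-isoflavone syntheses. The pyranone ring closes in a six-membered mode by attack of the enol oxygen on the electrophilic ring carbon C8a (formally 6-endo with respect to the C4a–C8a unit), and no lasting stereocentre arises because the sp3 centre C8a of 10 is erased on tautomerisation. The step needs capture at C8a (para) and not at C5 (ortho), and oxidation of the ring A phenol in preference to the enol, ring B and the product. The tether lets O1 reach only C5 and C8a, para capture gives the cross-conjugated dienone that is also a vinylogous ester through 7-OMe, the 2'-oxygen is masked as a benzyl ether, and the non-nucleophilic solvent suppresses intermolecular attack at C7. The product phenol is deactivated by the chromone carbonyl, so one equivalent of oxidant at low temperature should stop at 11.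

**Step 7**
Reactants: 11 3-[2-(benzyloxy)-3,4-dimethoxyphenyl]-6-hydroxy-7,8-dimethoxy-4H-chromen-4-one
Product: 13 (3S,4S)-3-[2-(benzyloxy)-3,4-dimethoxyphenyl]-7,8-dimethoxychromane-4,6-diol, via racemising isoflavanone 12 (not isolated)
Conditions: RuCl[(S,S)-TsDPEN](p-cymene) (cat.), HCO2H/Et3N azeotrope, DMF, 40 °C
Reagents that add atoms: none
Why: Noyori–Ikariya asymmetric transfer hydrogenation, a reaction type known for isoflavones, should first reduce the C2=C3 bond to isoflavanone 12, whose C3–H epimerises under Et3N; the (S,S)-catalyst then reduces the (3S)-ketone faster, delivering hydride to C4 anti to the 3-aryl group, so that dynamic kinetic resolution sets C3 (S) and C4 (S) as the cis-carbinol.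

**Step 8**
Reactants: 13 (3S,4S)-3-[2-(benzyloxy)-3,4-dimethoxyphenyl]-7,8-dimethoxychromane-4,6-diol
Product: 14 (3S)-3-(2-hydroxy-3,4-dimethoxyphenyl)-7,8-dimethoxychroman-6-ol
Conditions: H2, Pd/C, EtOH, AcOH (trace), rt
Reagents that add atoms: none
Why: Catalytic hydrogenolysis should cleave both benzylic C–O bonds, the benzyl ether and the C4 carbinol (activated by the para 7-OMe of ring A), without touching C3, so the (3S) centre is carried unchanged into the target.

**Compound list**
1 | 2-hydroxy-3,4-dimethoxybenzaldehyde | COc1ccc(C=O)c(O)c1OC | starting material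
2 | 2-(benzyloxy)-3,4-dimethoxybenzaldehyde | COc1ccc(C=O)c(OCc2ccccc2)c1OC | intermediate
3 | [2-(benzyloxy)-3,4-dimethoxyphenyl]methanol | COc1ccc(CO)c(OCc2ccccc2)c1OC | intermediate
4 | 2-(benzyloxy)-1-(chloromethyl)-3,4-dimethoxybenzene | COc1ccc(CCl)c(OCc2ccccc2)c1OC | intermediate
5 | methyl 3-hydroxy-4,5-dimethoxybenzoate | COC(=O)c1cc(O)c(OC)c(OC)c1 | starting material
6 | 3-hydroxy-N,4,5-trimethoxy-N-methylbenzamide | CON(C)C(=O)c1cc(O)c(OC)c(OC)c1 | intermediate
7 | {[2-(benzyloxy)-3,4-dimethoxyphenyl]methyl}magnesium chloride | COc1ccc(C[Mg]Cl)c(OCc2ccccc2)c1OC | intermediate (not isolated)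
8 | 2-[2-(benzyloxy)-3,4-dimethoxyphenyl]-1-(3-hydroxy-4,5-dimethoxyphenyl)ethan-1-one | COc1ccc(CC(=O)c2cc(O)c(OC)c(OC)c2)c(OCc3ccccc3)c1OC | intermediate
9 | 2-[2-(benzyloxy)-3,4-dimethoxyphenyl]-3-hydroxy-1-(3-hydroxy-4,5-dimethoxyphenyl)prop-2-en-1-one (hydroxymethylene tautomer of the α-formyl ketone) | COc1ccc(C(=CO)C(=O)c2cc(O)c(OC)c(OC)c2)c(OCc3ccccc3)c1OC | intermediate (not isolated)
10 | 3-[2-(benzyloxy)-3,4-dimethoxyphenyl]-7,8-dimethoxy-8aH-chromene-4,6-dione | COc1ccc(C2=COC3C(=CC(=O)C(OC)=C3OC)C2=O)c(OCc4ccccc4)c1OC | intermediate (not isolated)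
11 | 3-[2-(benzyloxy)-3,4-dimethoxyphenyl]-6-hydroxy-7,8-dimethoxy-4H-chromen-4-one | COc1ccc(-c2coc3c(OC)c(OC)c(O)cc3c2=O)c(OCc4ccccc4)c1OC | intermediate
12 | 3-[2-(benzyloxy)-3,4-dimethoxyphenyl]-6-hydroxy-7,8-dimethoxychroman-4-one (C3 epimerising) | COc1ccc(C2COc3c(OC)c(OC)c(O)cc3C2=O)c(OCc4ccccc4)c1OC | intermediate (not isolated)
13 | (3S,4S)-3-[2-(benzyloxy)-3,4-dimethoxyphenyl]-7,8-dimethoxychromane-4,6-diol | COc1ccc([C@H]2COc3c(cc(O)c(OC)c3OC)[C@H]2O)c(OCc4ccccc4)c1OC | intermediate
14 | (3S)-3-(2-hydroxy-3,4-dimethoxyphenyl)-7,8-dimethoxychroman-6-ol | COc1ccc([C@H]2COc3c(cc(O)c(OC)c3OC)C2)c(O)c1OC | target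

Total step count: 8. Longest linear sequence: 7 steps (steps 1, 2, 3, 5, 6, 7, 8).

**Steps most likely to fail**

Step 6 (key step). The oxidised ring may be captured at C5 (ortho) instead of C8a, or at C8a by carbon C6' of ring B in place of O1. The enol may be oxidised in place of the phenol, or the product phenol may be oxidised further. The fallback uses known chemistry, sets out from 8 and comes back at 11. The oxygen is first placed at C8a by para-selective Teuber oxidation of phenol 8 with (KSO3)2NO (aqueous acetone, KH2PO4) to the quinone 2-{[2-(benzyloxy)-3,4-dimethoxyphenyl]acetyl}-5,6-dimethoxycyclohexa-2,5-diene-1,4-dione F1. This is reduced at once with Na2S2O4 to the hydroquinone 2-[2-(benzyloxy)-3,4-dimethoxyphenyl]-1-(2,5-dihydroxy-3,4-dimethoxyphenyl)ethan-1-one F2. The 2-hydroxy ketone of F2 is then closed with a C1 unit in the classical deoxybenzoin-to-isoflavone manner (BF3·OEt2, DMF, MeSO2Cl, 70 °C) to give 11.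

Step 7. Conjugate reduction of the vinylogous ester may be sluggish, the free phenol may inhibit the catalyst, or epimerisation at C3 may be too slow for good enantio- and diastereocontrol. The fallback sets out from 11 and comes back at 14. NaBH4 (EtOH/THF) should reduce 11 to the racemic carbinol 3-[2-(benzyloxy)-3,4-dimethoxyphenyl]-7,8-dimethoxychromane-4,6-diol F3. Acid-catalysed dehydration (p-TsOH, toluene, heat) should give the isoflav-3-ene 3-[2-(benzyloxy)-3,4-dimethoxyphenyl]-7,8-dimethoxy-2H-chromen-6-ol F4. Asymmetric hydrogenation of this cyclic trisubstituted alkene with [Ir(cod)(tBu-PHOX)]B[C6H3(CF3)2]4 and H2 in CH2Cl2, the ligand enantiomer chosen for the (S)-product, should give (3S)-3-[2-(benzyloxy)-3,4-dimethoxyphenyl]-7,8-dimethoxychroman-6-ol F5. Debenzylation of F5 (H2, Pd/C, EtOH) gives 14.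

Step 8. Acid-assisted ionisation at C4 may be followed by loss of the C3 proton to the isoflav-3-ene before hydrogen is delivered, which would erode the C3 configuration; the C4–O bond may also be cleaved incompletely. The fallback sets out from 13 and comes back at 14. Debenzylation under neutral conditions (H2, Pd/C, EtOAc) should give (3S,4S)-3-(2-hydroxy-3,4-dimethoxyphenyl)-7,8-dimethoxychromane-4,6-diol F6. Catalytic acid (p-TsOH, CH2Cl2, 0 °C) should close F6 to the cis-pterocarpan (6aS,11aS)-3,4,9,10-tetramethoxy-6a,11a-dihydro-6H-[1]benzofuro[3,2-c]chromen-2-ol F7, the 2'-OH capturing C4 intramolecularly faster than elimination. Hydrogenolysis of the benzylic aryl ether C–O bond of this temporary ring (H2, Pd/C, EtOH) releases the 2'-OH and gives 14.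

**Further compounds**
F1 | step 6 | 2-{[2-(benzyloxy)-3,4-dimethoxyphenyl]acetyl}-5,6-dimethoxycyclohexa-2,5-diene-1,4-dione | COc1ccc(CC(=O)C2=CC(=O)C(OC)=C(OC)C2=O)c(OCc3ccccc3)c1OC
F2 | step 6 | 2-[2-(benzyloxy)-3,4-dimethoxyphenyl]-1-(2,5-dihydroxy-3,4-dimethoxyphenyl)ethan-1-one | COc1ccc(CC(=O)c2cc(O)c(OC)c(OC)c2O)c(OCc3ccccc3)c1OC
F3 | step 7 | 3-[2-(benzyloxy)-3,4-dimethoxyphenyl]-7,8-dimethoxychromane-4,6-diol (racemic) | COc1ccc(C2COc3c(OC)c(OC)c(O)cc3C2O)c(OCc4ccccc4)c1OC
F4 | step 7 | 3-[2-(benzyloxy)-3,4-dimethoxyphenyl]-7,8-dimethoxy-2H-chromen-6-ol | COc1ccc(C2=Cc3cc(O)c(OC)c(OC)c3OC2)c(OCc4ccccc4)c1OC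
F5 | step 7 | (3S)-3-[2-(benzyloxy)-3,4-dimethoxyphenyl]-7,8-dimethoxychroman-6-ol | COc1ccc([C@H]2COc3c(cc(O)c(OC)c3OC)C2)c(OCc4ccccc4)c1OC
F6 | step 8 | (3S,4S)-3-(2-hydroxy-3,4-dimethoxyphenyl)-7,8-dimethoxychromane-4,6-diol | COc1ccc([C@H]2COc3c(cc(O)c(OC)c3OC)[C@H]2O)c(O)c1OC
F7 | step 8 | (6aS,11aS)-3,4,9,10-tetramethoxy-6a,11a-dihydro-6H-[1]benzofuro[3,2-c]chromen-2-ol | COc1ccc2[C@H]3COc4c(cc(O)c(OC)c4OC)[C@H]3Oc2c1OC
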